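## Retrosynthetic overview

1. The C7 hydroxyl goes in last by α'-hydroxylation of the kinetic enolate. Before that, the ring allylic alcohol is acylated with the complete (6R)-dienoic acid, which is made by ene–diene cross metathesis of a tertiary allylic alcohol from Sharpless epoxidation.
2. The linear dienone comes from the enone by γ,δ-dehydrogenation. The enone and the secondary methyl come from one hydrogenation of a cross-conjugated dienone that carries an exocyclic methylene.
3. Key step, in place of a Robinson annulation: a Pd-catalysed enantioselective dearomative cyclisation of a p-cresol-type phenol onto a meta-tethered 2-bromoallylic alcohol. It makes the C4a–C5 bond and the quaternary stereocentre.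
4. Ring order: the ketone ring is the original arene. The carbinol ring is closed in the key step. All later stereocentres (C5, C7) are relayed from C4a.
5. The cyclisation precursor comes from a B-alkyl Suzuki coupling of 3-iodo-4-methylphenol with (S)-2-bromopenta-1,4-dien-3-ol, which is obtained by Sharpless kinetic resolution.

Assumption: 3-iodo-4-methylphenol, (2E)-penta-2,4-dienoic acid, both tartrate esters and a P-chiral AntPhos-type monophosphine are taken as purchasable. Locants in the "Why" lines follow the naphthalenone names.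

## Route

Step 1
Reactants: 1 acrolein
Product: 3 2-bromoacrolein, via 2,3-dibromopropanal 2 (not isolated)
Conditions: Br2, CH2Cl2, −78 to 0 °C; then Et3N, 0 °C
Reagents that add atoms: bromine, BrBr
Why: Electrophilic bromine addition to the enal followed by E1cB dehydrobromination of the acidic α-H (bromination–dehydrobromination) gives the α-bromo enal; no stereocentre is formed.

Step 2
Reactants: 3 2-bromoacrolein; 4 vinylmagnesium bromide
Product: 5 rac-2-bromopenta-1,4-dien-3-ol
Conditions: THF, −78 °C; sat. aq NH4Cl
Reagents that add atoms: none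
Why: Grignard 1,2-addition to a reactive enal at low temperature gives the racemic bis-allylic alcohol.

Step 3
Reactants: 5 rac-2-bromopenta-1,4-dien-3-ol
Product: 6 (3S)-2-bromopenta-1,4-dien-3-ol
Conditions: Ti(OiPr)4 (0.15 equiv), L-(+)-DIPT (0.2 equiv), TBHP (0.6 equiv), 4 Å MS, CH2Cl2, −20 °C, to ca. 55 % conversion
Reagents that add atoms: none
Why: In this Sharpless kinetic resolution only the electron-rich vinyl group is epoxidised and the bromoalkene is inert, so with L-(+)-tartrate the (R)-alcohol is consumed and the slow-reacting (S)-alcohol is recovered in high ee, which fixes the future C6 carbinol.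

Step 4
Reactants: 6 (3S)-2-bromopenta-1,4-dien-3-ol; 7 3-iodo-4-methylphenol
Product: 9 (3S)-2-bromo-5-(5-hydroxy-2-methylphenyl)pent-1-en-3-ol, via bis-BBN adduct 8 (not isolated)
Conditions: 9-BBN (2.1 equiv), THF, 0 °C to rt; then 7, PdCl2(dppf) (5 mol %), aq K3PO4, DMF, rt
Reagents that add atoms: none
Why: 9-BBN hydroborates the monosubstituted alkene far faster than the bromoalkene, and the B-alkyl Suzuki–Miyaura coupling takes place at the aryl iodide at room temperature, which undergoes oxidative addition much faster than the 1,1-disubstituted alkenyl bromide; the carbinol centre is untouched.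

Step 5
Reactants: 9 (3S)-2-bromo-5-(5-hydroxy-2-methylphenyl)pent-1-en-3-ol
Product: 10 (4aS,6S)-6-hydroxy-4a-methyl-5-methylidene-5,6,7,8-tetrahydronaphthalen-2(4aH)-one
Conditions: [Pd(cinnamyl)Cl]2 (2.5 mol %), P-chiral AntPhos-type ligand (6 mol %), K2CO3 (2 equiv), toluene, 90 °C
Reagents that add atoms: none
Why: Proposed new method: Pd(0) inserts into the alkenyl C–Br bond, the potassium phenoxide binds, its methyl-bearing para carbon attacks Pd(II), and C–C reductive elimination closes the six-membered ring to the 4,4-disubstituted cyclohexadienone, with the ligand choosing the arene face (new quaternary centre 4aS, matched with the 6S carbinol, which cannot chelate Pd because that would need a four-membered ring); the closest known reaction type is the Pd-catalysed enantioselective dearomative cyclisation of p-alkylphenols carrying a meta-tethered aryl bromide, and alkenyl-Pd(II) species already dearomatise phenols in spiroannulations, so only the alkenyl bromide partner is new.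

Step 6
Reactants: 10 (4aS,6S)-6-hydroxy-4a-methyl-5-methylidene-5,6,7,8-tetrahydronaphthalen-2(4aH)-one
Product: 11 (4aR,5R,6S)-6-hydroxy-4a,5-dimethyl-4,4a,5,6,7,8-hexahydronaphthalen-2(3H)-one
Conditions: H2 (4 atm), RhCl(PPh3)3 (10 mol %), benzene–EtOH, rt
Reagents that add atoms: none
Why: Homogeneous Wilkinson hydrogenation reduces the disubstituted C3=C4 bond of a cross-conjugated dienone and the 1,1-disubstituted alkene but leaves the trisubstituted enone bond, and H2 reaches the exocyclic methylene from the face opposite the angular methyl and the axial hydroxyl, so the new C5 methyl ends up cis to both (5R).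

Step 7
Reactants: 11 (4aR,5R,6S)-6-hydroxy-4a,5-dimethyl-4,4a,5,6,7,8-hexahydronaphthalen-2(3H)-one
Product: 12 (4aR,5R,6S)-6-hydroxy-4a,5-dimethyl-4,4a,5,6-tetrahydronaphthalen-2(3H)-one
Conditions: chloranil (1.3 equiv), t-BuOH, reflux
Reagents that add atoms: none
Why: Quinone dehydrogenation through the thermodynamic extended dienol (hydride loss from C7) turns a 4-en-3-one-type enone into the linear 4,6-dienone type, chloranil does not oxidise the secondary alcohol, and no stereocentre is touched.

Step 8
Reactants: 13 but-1-yne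
Product: 16 (E)-3-methylpent-2-en-1-ol, via dimethyl alkenylalane 14 (not isolated), via lithium alanate 15 (not isolated)
Conditions: Me3Al, Cp2ZrCl2 (20 mol %), CH2Cl2, 0 °C to rt; n-BuLi, THF, −78 °C; (CH2O)n, rt; aq HCl
Reagents that add atoms: trimethylaluminium, C[Al](C)C; paraformaldehyde (as formaldehyde), C=O
Why: Negishi Zr-catalysed syn-carboalumination places methyl on the internal carbon and Al on the terminus, and trapping the alanate with formaldehyde occurs with retention, which gives the pure E trisubstituted allylic alcohol.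

Step 9
Reactants: 16 (E)-3-methylpent-2-en-1-ol
Product: 17 [(2R,3R)-3-ethyl-3-methyloxiran-2-yl]methanol
Conditions: Ti(OiPr)4 (5 mol %), D-(−)-DET (6 mol %), TBHP, 4 Å MS, CH2Cl2, −20 °C
Reagents that add atoms: tert-butyl hydroperoxide, CC(C)(C)OO
Why: Sharpless asymmetric epoxidation of a geraniol-type E allylic alcohol with D-(−)-tartrate gives the (2R,3R)-epoxide, which sets the fully substituted C–O centre of the side chain.

Step 10
Reactants: 17 [(2R,3R)-3-ethyl-3-methyloxiran-2-yl]methanol
Product: 18 (2R,3S)-2-ethyl-3-(iodomethyl)-2-methyloxirane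
Conditions: I2, PPh3, imidazole, CH2Cl2, 0 °C
Reagents that add atoms: iodine, II
Why: Appel-type iodination of the primary alcohol proceeds by SN2 at CH2 and leaves both epoxide carbons untouched (the descriptor at the CH changes only through CIP priorities).

Step 11
Reactants: 18 (2R,3S)-2-ethyl-3-(iodomethyl)-2-methyloxirane
Product: 19 (3R)-3-methylpent-1-en-3-ol
Conditions: Zn dust, AcOH (2 equiv), MeOH, 0 °C to rt
Reagents that add atoms: none
Why: Zinc insertion into the C–I bond and β-elimination (reductive epoxide opening, Boord type) break only the secondary C–O bond, so the tertiary carbinol keeps its configuration (R).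

Step 12
Reactants: 19 (3R)-3-methylpent-1-en-3-ol; 20 (2E)-penta-2,4-dienoic acid
Product: 21 (2E,4E,6R)-6-hydroxy-6-methylocta-2,4-dienoic acid
Conditions: Hoveyda–Grubbs II (5 mol %), 19 (3 equiv), CH2Cl2, 40 °C
Reagents that add atoms: none
Why: Ene–diene cross metathesis engages only the terminal double bond of the dienoic acid because the α,β-bond is deactivated, and the unprotected tertiary allylic alcohol is a slow-homodimerising partner that gives the E alkene.

Step 13
Reactants: 12 (4aR,5R,6S)-6-hydroxy-4a,5-dimethyl-4,4a,5,6-tetrahydronaphthalen-2(3H)-one; 21 (2E,4E,6R)-6-hydroxy-6-methylocta-2,4-dienoic acid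
Product: 23 (1R,2S,8aR)-1,8a-dimethyl-6-oxo-1,2,6,7,8,8a-hexahydronaphthalen-2-yl (2E,4E,6R)-6-hydroxy-6-methylocta-2,4-dienoate, via Yamaguchi mixed anhydride 22 (not isolated)
Conditions: 2,4,6-trichlorobenzoyl chloride, Et3N, toluene, rt; then 12, DMAP, rt to 40 °C
Reagents that add atoms: none
Why: Yamaguchi esterification acylates the hindered secondary allylic alcohol with retention (the C–O bond is not broken), while the tertiary alcohol of the acid is too hindered to compete.

Step 14
Reactants: 23 (1R,2S,8aR)-1,8a-dimethyl-6-oxo-1,2,6,7,8,8a-hexahydronaphthalen-2-yl (2E,4E,6R)-6-hydroxy-6-methylocta-2,4-dienoate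
Product: 25 (1R,2S,7R,8aR)-7-hydroxy-1,8a-dimethyl-6-oxo-1,2,6,7,8,8a-hexahydronaphthalen-2-yl (2E,4E,6R)-6-hydroxy-6-methylocta-2,4-dienoate (CNP0260852.1), via dilithio enolate alkoxide 24 (not isolated)
Conditions: LiHMDS (2.3 equiv), THF, −78 °C; 2-(phenylsulfonyl)-3-phenyloxaziridine, −78 °C; AcOH
Reagents that add atoms: 2-(phenylsulfonyl)-3-phenyloxaziridine, O=S(=O)(c1ccccc1)N1OC1c1ccccc1
Why: Kinetic α'-deprotonation of the linear dienone (the dienoate has no enolisable H, and the tertiary OH only takes one equivalent of base) followed by Davis oxaziridine hydroxylation delivers oxygen to the enolate face opposite the axial angular methyl, giving the equatorial (7R)-ketol, which is also the thermodynamic epimer.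

## Compound list

| No. | Name | SMILES | Role |
|---|---|---|---|
| 1 | acrolein | C=CC=O | starting material |
| 2 | 2,3-dibromopropanal (racemic) | O=CC(Br)CBr | intermediate |
| 3 | 2-bromoacrolein | C=C(Br)C=O | intermediate |
| 4 | vinylmagnesium bromide | C=C[Mg]Br | starting material |
| 5 | rac-2-bromopenta-1,4-dien-3-ol | C=CC(O)C(Br)=C | intermediate |
| 6 | (3S)-2-bromopenta-1,4-dien-3-ol | C=C[C@H](O)C(Br)=C | intermediate |
| 7 | 3-iodo-4-methylphenol | Cc1ccc(O)cc1I | starting material |
| 8 | bis-BBN adduct of 6 (O-borinate, terminal C-borane) | C=C(Br)[C@@H](OB1C2CCCC1CCC2)CCB1C2CCCC1CCC2 | intermediate |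
| 9 | (3S)-2-bromo-5-(5-hydroxy-2-methylphenyl)pent-1-en-3-ol | C=C(Br)[C@@H](O)CCc1cc(O)ccc1C | intermediate |
| 10 | (4aS,6S)-6-hydroxy-4a-methyl-5-methylidene-5,6,7,8-tetrahydronaphthalen-2(4aH)-one | O[C@H]1CCC2=CC(=O)C=C[C@]2(C)C1=C | intermediate |
| 11 | (4aR,5R,6S)-6-hydroxy-4a,5-dimethyl-4,4a,5,6,7,8-hexahydronaphthalen-2(3H)-one | O[C@H]1CCC2=CC(=O)CC[C@]2(C)[C@H]1C | intermediate |
| 12 | (4aR,5R,6S)-6-hydroxy-4a,5-dimethyl-4,4a,5,6-tetrahydronaphthalen-2(3H)-one | O[C@H]1C=CC2=CC(=O)CC[C@]2(C)[C@H]1C | intermediate |
| 13 | but-1-yne | CCC#C | starting material |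
| 14 | dimethyl[(E)-2-methylbut-1-enyl]alane | CC/C(C)=C/[Al](C)C | intermediate |
| 15 | lithium butyl(dimethyl)[(E)-2-methylbut-1-enyl]alanate | CC/C(C)=C/[Al-](C)(C)CCCC.[Li+] | intermediate |
| 16 | (E)-3-methylpent-2-en-1-ol | CC/C(C)=C/CO | intermediate |
| 17 | [(2R,3R)-3-ethyl-3-methyloxiran-2-yl]methanol | CC[C@@]1(C)O[C@@H]1CO | intermediate |
| 18 | (2R,3S)-2-ethyl-3-(iodomethyl)-2-methyloxirane | CC[C@@]1(C)O[C@@H]1CI | intermediate |
| 19 | (3R)-3-methylpent-1-en-3-ol | CC[C@@](C)(O)C=C | intermediate |
| 20 | (2E)-penta-2,4-dienoic acid | C=C/C=C/C(=O)O | starting material |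
| 21 | (2E,4E,6R)-6-hydroxy-6-methylocta-2,4-dienoic acid | CC[C@@](C)(O)/C=C/C=C/C(=O)O | intermediate |
| 22 | mixed anhydride of 21 with 2,4,6-trichlorobenzoic acid | CC[C@@](C)(O)/C=C/C=C/C(=O)OC(=O)c1c(Cl)cc(Cl)cc1Cl | intermediate |
| 23 | (1R,2S,8aR)-1,8a-dimethyl-6-oxo-1,2,6,7,8,8a-hexahydronaphthalen-2-yl (2E,4E,6R)-6-hydroxy-6-methylocta-2,4-dienoate | CC[C@@](C)(O)/C=C/C=C/C(=O)O[C@H]1C=CC2=CC(=O)CC[C@]2(C)[C@H]1C | intermediate |
| 24 | dilithium salt of 23 (C6–C7 enolate and tertiary alkoxide) | CC[C@@](C)([O-])/C=C/C=C/C(=O)O[C@H]1C=CC2=CC([O-])=CC[C@]2(C)[C@H]1C.[Li+].[Li+] | intermediate |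
| 25 | (1R,2S,7R,8aR)-7-hydroxy-1,8a-dimethyl-6-oxo-1,2,6,7,8,8a-hexahydronaphthalen-2-yl (2E,4E,6R)-6-hydroxy-6-methylocta-2,4-dienoate | CC[C@@](C)(O)/C=C/C=C/C(=O)O[C@H]1C=CC2=CC(=O)[C@H](O)C[C@]2(C)[C@H]1C | target |

## Step count and risk

Total step count: 14.
Longest linear sequence: 9 steps (1–7, 13, 14), from acrolein.

The three steps most likely to fail are 5, 6 and 7.

**Step 5 (dearomative cyclisation).** The main risks are attack at the free ortho carbon, hydrodebromination, and low ee with an alkenyl rather than an aryl bromide. The fallback sets out from 9 and comes back at 10. It replaces the Pd(0)/Pd(II) C–C reductive elimination with π-acid catalysis. Compound 9 is dehydrobrominated with TBAF·3H2O in DMF at 60 °C to (3S)-5-(5-hydroxy-2-methylphenyl)pent-1-yn-3-ol F1. A cationic gold(I) complex (a chiral bisphosphine digold catalyst, or IPrAuNTf2 under control by the carbinol centre) then activates the terminal alkyne. The phenol para carbon attacks in a 6-exo-dig mode, and protodeauration leaves the exocyclic methylene, which gives 10 directly.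

**Step 6 (double hydrogenation).** The risks are that the neopentyl-type exocyclic methylene is too hindered for the Rh catalyst, or that the allylic alcohol isomerises. The fallback sets out from 10 and comes back at 11. It uses that isomerisation deliberately.
- A transition-metal hydride catalyst (H2-activated cationic Ir or a CpRu(MeCN)3+ salt) carries out the redox isomerisation of the allylic alcohol to (4aR,5R)-4a,5-dimethyl-4a,5,7,8-tetrahydronaphthalene-2,6-dione F2. DBU equilibrates the C5 methyl to the equatorial, cis position.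
- Wilkinson hydrogenation then has to reduce only the unhindered C3=C4 bond. This gives (4aR,5R)-4a,5-dimethyl-4,4a,7,8-tetrahydronaphthalene-2,6(3H,5H)-dione F3.
- L-Selectride at −78 °C attacks the saturated ketone from the face opposite the axial angular methyl and gives the axial (6S)-alcohol 11. The β,β-disubstituted enone stays intact.

**Step 7 (chloranil dehydrogenation).** The risk is that hydride abstraction next to the carbinol carbon is slow, so that over-oxidation competes. The fallback sets out from 11 and comes back at 12. It replaces hydride abstraction with enol-silane/Pd(II) chemistry.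
- TBSOTf and Et3N give (4aR,5R,6S)-2,6-bis(tert-butyldimethylsilyloxy)-4a,5-dimethyl-3,4,4a,5,6,7-hexahydronaphthalene F4, the thermodynamic extended dienol ether.
- Saegusa–Ito oxidation with Pd(OAc)2 in MeCN/DMSO gives (4aR,5R,6S)-6-(tert-butyldimethylsilyloxy)-4a,5-dimethyl-4,4a,5,6-tetrahydronaphthalen-2(3H)-one F5.
- HF·pyridine removes the silyl ether to give 12.

## Further compounds

F1 | step 5 | (3S)-5-(5-hydroxy-2-methylphenyl)pent-1-yn-3-ol | C#C[C@@H](O)CCc1cc(O)ccc1C
F2 | step 6 | (4aR,5R)-4a,5-dimethyl-4a,5,7,8-tetrahydronaphthalene-2,6-dione | O=C1CCC2=CC(=O)C=C[C@]2(C)[C@H]1C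
F3 | step 6 | (4aR,5R)-4a,5-dimethyl-4,4a,7,8-tetrahydronaphthalene-2,6(3H,5H)-dione | O=C1CCC2=CC(=O)CC[C@]2(C)[C@H]1C
F4 | step 7 | (4aR,5R,6S)-2,6-bis(tert-butyldimethylsilyloxy)-4a,5-dimethyl-3,4,4a,5,6,7-hexahydronaphthalene | CC(C)(C)[Si](C)(C)O[C@H]1CC=C2C=C(O[Si](C)(C)C(C)(C)C)CC[C@]2(C)[C@H]1C
F5 | step 7 | (4aR,5R,6S)-6-(tert-butyldimethylsilyloxy)-4a,5-dimethyl-4,4a,5,6-tetrahydronaphthalen-2(3H)-one | CC(C)(C)[Si](C)(C)O[C@H]1C=CC2=CC(=O)CC[C@]2(C)[C@H]1C
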